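**Retrosynthetic overview**

- The route rests on ring G and its copies, rings E and C. Each is a benzene with five contiguous oxygen-bearing carbons (C1–C5) and a single CH (C6). C1–C4 with their oxygens map onto a squarate and C5/C6 onto a 1-methoxyvinyl group.
- Key disconnection: the C1–C6 bond of ring G, by thermal ring expansion of a 4-methoxy-4-(1-methoxyvinyl)cyclobutenone that already carries ring H as the aryloxy group on its C2.
- The same squarate cycle then builds ring E on the ring F phenol and ring C on the ring D phenol. Each cycle is semisquaric chloride esterification, addition of 1-methoxyvinyllithium with MeOTf trapping, then thermolysis.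
- Rings F, D and B enter as 5-(benzyloxy)-2-iodo-1,3-dimethoxybenzene by CuI-catalysed Ullmann etherification of the newly freed C1 phenol, followed by hydrogenolysis. Ring A enters as 2-iodo-1,3,5-trimethoxybenzene, and BBr3 removes all methyl ethers at the end.
- Ring order: H (bought) → G formed → F attached → E formed → D attached → C formed → B attached → A attached.

Key step: step 6

**Remarks**

- Rings are lettered A to H along the chain. C1 of a ring is the carbon whose ether oxygen points toward ring A (in ring A, the carbon with its only ether oxygen). In rings G, E and C the ether oxygen toward ring H is on C2, C3–C5 carry OH and C6 is CH. In rings F, D and B the ether oxygen toward ring H is on C4 and C3/C5 carry OH.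
- In oligomer names every oxygen not mentioned is a methyl ether.
- The target has no stereocentre. The cyclobutenones and their lithium alkoxides carry one quaternary stereocentre, are made as racemates, and lose it on aromatisation.
- The THF solution of 1-methoxyvinyllithium 7 (step 4) is not stored. It is prepared on the scale needed immediately before each of steps 5, 13 and 18.
- Assumption: 2-iodo-1,3,5-trimethoxybenzene is taken as commercially available.

**Route**

Step 1
Reactants: 1 squaric acid (3,4-dihydroxycyclobut-3-ene-1,2-dione)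
Product: 2 3,4-dichlorocyclobut-3-ene-1,2-dione (squaryl dichloride)
Conditions: (COCl)2, DMF (cat.), CH2Cl2, reflux
Reagents that add atoms: oxalyl chloride, ClC(=O)C(=O)Cl
Why: Chlorodehydroxylation of the two vinylogous carboxylic acid OH groups through a Vilsmeier-type chloroiminium species (acid chloride formation), the standard entry to squaryl dichloride.

Step 2
Reactants: 2 3,4-dichlorocyclobut-3-ene-1,2-dione
Product: 3 3-chloro-4-methoxycyclobut-3-ene-1,2-dione
Conditions: MeOH (1.0 equiv), CH2Cl2, 0 °C to rt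
Reagents that add atoms: methanol, CO
Why: Alcoholysis of a vinylogous acyl chloride by addition–elimination, which should stop at the mono-ester because the methoxy donor of 3 deactivates the remaining chlorine-bearing carbon toward a second substitution.

Step 3
Reactants: 3 3-chloro-4-methoxycyclobut-3-ene-1,2-dione; 4 3,4,5-trimethoxyphenol
Product: 5 3-methoxy-4-(3,4,5-trimethoxyphenoxy)cyclobut-3-ene-1,2-dione
Conditions: iPr2NEt, CH2Cl2, −78 to 0 °C
Reagents that add atoms: none
Why: Vinylogous O-acylation of the phenol (addition–elimination at the chlorine-bearing carbon of the semisquaric chloride), in which chloride departs far more readily than methoxide so that the methyl ester is kept and the mixed aryl methyl squarate results.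

Step 4
Reactants: 6 methyl vinyl ether
Product: 7 1-methoxyvinyllithium (THF solution, used directly in steps 5, 13 and 18)
Conditions: t-BuLi, THF, −78 to 0 °C
Reagents that add atoms: tert-butyllithium, [Li]C(C)(C)C
Why: α-Lithiation of an enol ether, in which t-BuLi removes the vinylic hydrogen on the oxygen-bearing carbon (acidified by the inductive effect of oxygen and assisted by its coordination to lithium), the standard preparation of this acyl anion equivalent.

Step 5
Reactants: 5 3-methoxy-4-(3,4,5-trimethoxyphenoxy)cyclobut-3-ene-1,2-dione; 7 1-methoxyvinyllithium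
Product: 9 3,4-dimethoxy-4-(1-methoxyvinyl)-2-(3,4,5-trimethoxyphenoxy)cyclobut-2-en-1-one (racemic), via lithium alkoxide 8 (not isolated)
Conditions: 7 (THF solution), THF, −78 °C; then MeOTf, −78 to 0 °C
Reagents that add atoms: methyl trifluoromethanesulfonate, COS(=O)(=O)C(F)(F)F
Why: 1,2-Addition of a vinyllithium to a squarate ester should occur at the carbonyl that is vinylogous to the aryloxy oxygen (the weaker donor, so this carbonyl keeps more ketone character) and that is flanked by the small methoxy group, and the lithium alkoxide is then O-methylated in the same flask by MeOTf; the new quaternary stereocentre forms as a racemate, which is of no consequence because it becomes aromatic in step 6.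

Step 6
Reactants: 9 3,4-dimethoxy-4-(1-methoxyvinyl)-2-(3,4,5-trimethoxyphenoxy)cyclobut-2-en-1-one
Product: 12 3,4,5-trimethoxy-2-(3,4,5-trimethoxyphenoxy)phenol (H–G phenol with free OH at C1 of ring G), via dienylketene 10 (not isolated), via cyclohexadienone 11 (not isolated)
Conditions: toluene (degassed, dilute), 110 °C
Reagents that add atoms: none
Why: Thermal conrotatory 4π electrocyclic opening of the C1–C4 bond of 9 gives dienylketene 10, thermal disrotatory 6π electrocyclisation joins the ketene carbon to the vinyl CH2 (the new C1–C6 bond of ring G) to give cyclohexa-2,4-dienone 11, and enolisation of its CH2 delivers phenol 12. The closest known reaction type is the thermal ring expansion of squarate-derived 4-alkenyl-4-alkoxycyclobutenones to polyoxygenated phenols (Moore rearrangement). Ring G is closed as a six-membered carbocycle by 6π electrocyclisation of a 1,3,5-hexatriene in which the ketene C=C is one of the three double bonds; no stereocentre is created and the racemic quaternary carbon of 9 becomes aromatic C4. The selectivity needed is torquoselectivity in the ring opening: the methoxy donor on C4 rotates outward, which turns the 1-methoxyvinyl group inward and places it cis to the ketene, the only geometry that can cyclise. Because the C4 oxygen is already a methyl ether no hydroquinone or quinone can arise, so the former carbonyl oxygen ends as the single free hydroxyl at C1, next to the ring H ether at C2 and ready for the next O-arylation.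

Step 7
Reactants: 13 3,5-dimethoxyphenol
Product: 14 (3,5-dimethoxyphenoxy)triisopropylsilane
Conditions: TIPSCl, imidazole, DMF, rt
Reagents that add atoms: chlorotriisopropylsilane, CC(C)[Si](Cl)(C(C)C)C(C)C
Why: Silylation of the phenol with a silyl chloride and imidazole; the bulky, weakly coordinating TIPS ether is chosen because it does not direct lithiation to its ortho positions.

Step 8
Reactants: 14 (3,5-dimethoxyphenoxy)triisopropylsilane
Product: 16 (4-iodo-3,5-dimethoxyphenoxy)triisopropylsilane, via aryllithium 15 (not isolated)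
Conditions: n-BuLi, THF, 0 °C to rt; then I2, −78 °C to rt
Reagents that add atoms: iodine, II
Why: Directed ortho-metalation at C4, the only ring position flanked by two methoxy groups (cooperative direction, as for 1,3-dimethoxybenzene) while the TIPS ether shields C2 and C6, followed by iodinolysis of the aryllithium.

Step 9
Reactants: 16 (4-iodo-3,5-dimethoxyphenoxy)triisopropylsilane
Product: 18 5-(benzyloxy)-2-iodo-1,3-dimethoxybenzene (ring F/D/B unit), via caesium phenolate 17 (not isolated)
Conditions: CsF, BnBr, DMF, rt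
Reagents that add atoms: benzyl bromide, BrCc1ccccc1
Why: Fluoride-induced desilylation gives the phenolate, which is benzylated in the same flask (Williamson ether synthesis); the benzyl ether, unlike the silyl ether, withstands the basic copper coupling and is later removed by hydrogenolysis without touching methyl ethers.

Step 10
Reactants: 12 3,4,5-trimethoxy-2-(3,4,5-trimethoxyphenoxy)phenol; 18 5-(benzyloxy)-2-iodo-1,3-dimethoxybenzene
Product: 19 5-(benzyloxy)-1,3-dimethoxy-2-[3,4,5-trimethoxy-2-(3,4,5-trimethoxyphenoxy)phenoxy]benzene (H–G–F benzyl ether)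
Conditions: CuI (cat.), picolinic acid, K3PO4, DMSO, 110 °C, argon
Reagents that add atoms: none
Why: Ullmann-type copper-catalysed diaryl ether synthesis with a picolinate ligand, a system suited to ortho-substituted partners; 12 has a single free OH and 18 none, so only the G C1–O–F C4 bond can form, and the ortho methoxy groups of 18 can assist by coordinating copper.

Step 11
Reactants: 19 H–G–F benzyl ether
Product: 20 3,5-dimethoxy-4-[3,4,5-trimethoxy-2-(3,4,5-trimethoxyphenoxy)phenoxy]phenol (H–G–F phenol with free OH at C1 of ring F)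
Conditions: H2 (1 atm), Pd/C, EtOAc–MeOH, rt
Reagents that add atoms: none
Why: Catalytic hydrogenolysis of the aryl benzyl ether, which leaves aryl methyl ethers and diaryl ethers untouched and frees the C1 hydroxyl of ring F.

Step 12
Reactants: 20 H–G–F phenol; 3 3-chloro-4-methoxycyclobut-3-ene-1,2-dione
Product: 21 H–G–F methyl squarate (3-methoxy-4-aryloxycyclobut-3-ene-1,2-dione whose aryloxy group is the ring F C1 oxygen of 20)
Conditions: iPr2NEt, CH2Cl2, −78 to 0 °C
Reagents that add atoms: none
Why: Same vinylogous O-acylation as in step 3, now on the unhindered ring F phenol, with chloride again the only group displaced.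

Step 13
Reactants: 21 H–G–F methyl squarate; 7 1-methoxyvinyllithium
Product: 23 H–G–F cyclobutenone (3,4-dimethoxy-4-(1-methoxyvinyl)-2-aryloxycyclobut-2-en-1-one on the ring F C1 oxygen; racemic), via lithium alkoxide 22 (not isolated)
Conditions: 7 (THF solution), THF, −78 °C; then MeOTf, −78 to 0 °C
Reagents that add atoms: methyl trifluoromethanesulfonate, COS(=O)(=O)C(F)(F)F
Why: Same regioselective 1,2-addition of the vinyllithium to the squarate carbonyl vinylogous to the aryloxy group and in situ O-methylation as in step 5; the racemic quaternary centre is lost in step 14.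

Step 14
Reactants: 23 H–G–F cyclobutenone
Product: 26 H–G–F–E phenol (free OH at C1 of ring E), via dienylketene 24 (not isolated), via cyclohexadienone 25 (not isolated)
Conditions: toluene (degassed, dilute), 110 °C
Reagents that add atoms: none
Why: Same 4π ring opening, 6π electrocyclisation and enolisation (Moore rearrangement) as in step 6, here forming ring E with its C2 oxygen already bound to C1 of ring F and only its C1 hydroxyl free.

Step 15
Reactants: 26 H–G–F–E phenol; 18 5-(benzyloxy)-2-iodo-1,3-dimethoxybenzene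
Product: 27 H–G–F–E–D benzyl ether (benzyl ether at C1 of ring D)
Conditions: CuI (cat.), picolinic acid, K3PO4, DMSO, 110 °C, argon
Reagents that add atoms: none
Why: Same Ullmann-type diaryl ether synthesis as in step 10, joining C1 of ring E to C4 of ring D.

Step 16
Reactants: 27 H–G–F–E–D benzyl ether
Product: 28 H–G–F–E–D phenol (free OH at C1 of ring D)
Conditions: H2 (1 atm), Pd/C, EtOAc–MeOH, rt
Reagents that add atoms: none
Why: Catalytic hydrogenolysis of the single aryl benzyl ether, as in step 11.

Step 17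
Reactants: 28 H–G–F–E–D phenol; 3 3-chloro-4-methoxycyclobut-3-ene-1,2-dione
Product: 29 H–G–F–E–D methyl squarate (3-methoxy-4-aryloxycyclobut-3-ene-1,2-dione on the ring D C1 oxygen)
Conditions: iPr2NEt, CH2Cl2, −78 to 0 °C
Reagents that add atoms: none
Why: Same vinylogous O-acylation of a phenol by the semisquaric chloride as in steps 3 and 12.

Step 18
Reactants: 29 H–G–F–E–D methyl squarate; 7 1-methoxyvinyllithium
Product: 31 H–G–F–E–D cyclobutenone (3,4-dimethoxy-4-(1-methoxyvinyl)-2-aryloxycyclobut-2-en-1-one on the ring D C1 oxygen; racemic), via lithium alkoxide 30 (not isolated)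
Conditions: 7 (THF solution), THF, −78 °C; then MeOTf, −78 to 0 °C
Reagents that add atoms: methyl trifluoromethanesulfonate, COS(=O)(=O)C(F)(F)F
Why: Same regioselective vinyllithium 1,2-addition to the squarate and in situ O-methylation as in steps 5 and 13; the racemic quaternary centre is lost in step 19.

Step 19
Reactants: 31 H–G–F–E–D cyclobutenone
Product: 34 H–G–F–E–D–C phenol (free OH at C1 of ring C), via dienylketene 32 (not isolated), via cyclohexadienone 33 (not isolated)
Conditions: toluene (degassed, dilute), 110 °C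
Reagents that add atoms: none
Why: Same thermal cyclobutenone ring expansion (Moore rearrangement) as in steps 6 and 14, forming ring C with only its C1 hydroxyl free.

Step 20
Reactants: 34 H–G–F–E–D–C phenol; 18 5-(benzyloxy)-2-iodo-1,3-dimethoxybenzene
Product: 35 H–G–F–E–D–C–B benzyl ether (benzyl ether at C1 of ring B)
Conditions: CuI (cat.), picolinic acid, K3PO4, DMSO, 110 °C, argon
Reagents that add atoms: none
Why: Same Ullmann-type diaryl ether synthesis as in steps 10 and 15, joining C1 of ring C to C4 of ring B.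

Step 21
Reactants: 35 H–G–F–E–D–C–B benzyl ether
Product: 36 H–G–F–E–D–C–B phenol (free OH at C1 of ring B)
Conditions: H2 (1 atm), Pd/C, EtOAc–MeOH, rt
Reagents that add atoms: none
Why: Catalytic hydrogenolysis of the single aryl benzyl ether, as in steps 11 and 16.

Step 22
Reactants: 36 H–G–F–E–D–C–B phenol; 37 2-iodo-1,3,5-trimethoxybenzene
Product: 38 henicosamethyl ether of the target (all twenty-one hydroxyls of rings A to H as methyl ethers)
Conditions: CuI (cat.), picolinic acid, K3PO4, DMSO, 110 °C, argon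
Reagents that add atoms: none
Why: Same Ullmann-type etherification, now with the doubly ortho-methoxylated iodide that carries ring A, closing the chain with the B C1–O–A C1 bond.

Step 23
Reactants: 38 henicosamethyl ether of the target
Product: 39 CNP0206369.0 (target)
Conditions: BBr3 (excess), CH2Cl2, −78 °C to rt; then MeOH, H2O, argon
Reagents that add atoms: none
Why: Lewis acid-mediated cleavage of all twenty-one aryl methyl ethers by BBr3 (ether demethylation), to which diaryl ether bonds are inert; methanolysis of the borate esters releases the free polyphenol, which has no stereocentre.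

**Compound list**

1 | squaric acid (3,4-dihydroxycyclobut-3-ene-1,2-dione) | OC1=C(O)C(=O)C1=O | starting material
2 | 3,4-dichlorocyclobut-3-ene-1,2-dione | ClC1=C(Cl)C(=O)C1=O | intermediate
3 | 3-chloro-4-methoxycyclobut-3-ene-1,2-dione | COC1=C(Cl)C(=O)C1=O | intermediate
4 | 3,4,5-trimethoxyphenol | COc1cc(O)cc(OC)c1OC | starting material
5 | 3-methoxy-4-(3,4,5-trimethoxyphenoxy)cyclobut-3-ene-1,2-dione | COc1c(OC)cc(cc1OC)OC1=C(OC)C(=O)C1=O | intermediate
6 | methyl vinyl ether | COC=C | starting material
7 | 1-methoxyvinyllithium (THF solution) | [Li]C(=C)OC | intermediate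
8 | lithium alkoxide of 9 (racemic) | COc1c(OC)cc(cc1OC)OC1=C(OC)C([O-])(C(OC)=C)C1=O.[Li+] | intermediate
9 | 3,4-dimethoxy-4-(1-methoxyvinyl)-2-(3,4,5-trimethoxyphenoxy)cyclobut-2-en-1-one (racemic) | COc1c(OC)cc(cc1OC)OC1=C(OC)C(OC)(C(OC)=C)C1=O | intermediate
10 | (3Z)-3,4,5-trimethoxy-2-(3,4,5-trimethoxyphenoxy)hexa-1,3,5-trien-1-one (dienylketene) | COc1c(OC)cc(cc1OC)OC(=C=O)/C(OC)=C(OC)\C(OC)=C | intermediate
11 | 3,4,5-trimethoxy-2-(3,4,5-trimethoxyphenoxy)cyclohexa-2,4-dien-1-one | COc1c(OC)cc(cc1OC)OC1=C(OC)C(OC)=C(OC)CC1=O | intermediate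
12 | 3,4,5-trimethoxy-2-(3,4,5-trimethoxyphenoxy)phenol (H–G phenol) | COc1c(OC)cc(cc1OC)Oc1c(OC)c(OC)c(OC)cc1O | intermediate
13 | 3,5-dimethoxyphenol | COc1cc(O)cc(OC)c1 | starting material
14 | (3,5-dimethoxyphenoxy)triisopropylsilane | COc1cc(O[Si](C(C)C)(C(C)C)C(C)C)cc(OC)c1 | intermediate
15 | [2,6-dimethoxy-4-(triisopropylsilyloxy)phenyl]lithium | [Li]c1c(OC)cc(O[Si](C(C)C)(C(C)C)C(C)C)cc1OC | intermediate
16 | (4-iodo-3,5-dimethoxyphenoxy)triisopropylsilane | COc1cc(O[Si](C(C)C)(C(C)C)C(C)C)cc(OC)c1I | intermediate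
17 | caesium 4-iodo-3,5-dimethoxyphenolate | [Cs+].[O-]c1cc(OC)c(I)c(OC)c1 | intermediate
18 | 5-(benzyloxy)-2-iodo-1,3-dimethoxybenzene | COc1cc(OCc2ccccc2)cc(OC)c1I | intermediate
19 | H–G–F benzyl ether | COc1c(OC)cc(cc1OC)Oc1c(OC)c(OC)c(OC)cc1Oc1c(OC)cc(cc1OC)OCc1ccccc1 | intermediate
20 | H–G–F phenol (free OH at C1 of ring F) | COc1c(OC)cc(cc1OC)Oc1c(OC)c(OC)c(OC)cc1Oc1c(OC)cc(cc1OC)O | intermediate
21 | H–G–F methyl squarate | COc1c(OC)cc(cc1OC)Oc1c(OC)c(OC)c(OC)cc1Oc1c(OC)cc(cc1OC)OC1=C(OC)C(=O)C1=O | intermediate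
22 | lithium alkoxide of 23 (racemic) | COc1c(OC)cc(cc1OC)Oc1c(OC)c(OC)c(OC)cc1Oc1c(OC)cc(cc1OC)OC1=C(OC)C([O-])(C(OC)=C)C1=O.[Li+] | intermediate
23 | H–G–F cyclobutenone (racemic) | COc1c(OC)cc(cc1OC)Oc1c(OC)c(OC)c(OC)cc1Oc1c(OC)cc(cc1OC)OC1=C(OC)C(OC)(C(OC)=C)C1=O | intermediate
24 | H–G–F (Z)-dienylketene | COc1c(OC)cc(cc1OC)Oc1c(OC)c(OC)c(OC)cc1Oc1c(OC)cc(cc1OC)OC(=C=O)/C(OC)=C(OC)\C(OC)=C | intermediate
25 | H–G–F cyclohexa-2,4-dienone | COc1c(OC)cc(cc1OC)Oc1c(OC)c(OC)c(OC)cc1Oc1c(OC)cc(cc1OC)OC1=C(OC)C(OC)=C(OC)CC1=O | intermediate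
26 | H–G–F–E phenol (free OH at C1 of ring E) | COc1c(OC)cc(cc1OC)Oc1c(OC)c(OC)c(OC)cc1Oc1c(OC)cc(cc1OC)Oc1c(OC)c(OC)c(OC)cc1O | intermediate
27 | H–G–F–E–D benzyl ether | COc1c(OC)cc(cc1OC)Oc1c(OC)c(OC)c(OC)cc1Oc1c(OC)cc(cc1OC)Oc1c(OC)c(OC)c(OC)cc1Oc1c(OC)cc(cc1OC)OCc1ccccc1 | intermediate
28 | H–G–F–E–D phenol (free OH at C1 of ring D) | COc1c(OC)cc(cc1OC)Oc1c(OC)c(OC)c(OC)cc1Oc1c(OC)cc(cc1OC)Oc1c(OC)c(OC)c(OC)cc1Oc1c(OC)cc(cc1OC)O | intermediate
29 | H–G–F–E–D methyl squarate | COc1c(OC)cc(cc1OC)Oc1c(OC)c(OC)c(OC)cc1Oc1c(OC)cc(cc1OC)Oc1c(OC)c(OC)c(OC)cc1Oc1c(OC)cc(cc1OC)OC1=C(OC)C(=O)C1=O | intermediate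
30 | lithium alkoxide of 31 (racemic) | COc1c(OC)cc(cc1OC)Oc1c(OC)c(OC)c(OC)cc1Oc1c(OC)cc(cc1OC)Oc1c(OC)c(OC)c(OC)cc1Oc1c(OC)cc(cc1OC)OC1=C(OC)C([O-])(C(OC)=C)C1=O.[Li+] | intermediate
31 | H–G–F–E–D cyclobutenone (racemic) | COc1c(OC)cc(cc1OC)Oc1c(OC)c(OC)c(OC)cc1Oc1c(OC)cc(cc1OC)Oc1c(OC)c(OC)c(OC)cc1Oc1c(OC)cc(cc1OC)OC1=C(OC)C(OC)(C(OC)=C)C1=O | intermediate
32 | H–G–F–E–D (Z)-dienylketene | COc1c(OC)cc(cc1OC)Oc1c(OC)c(OC)c(OC)cc1Oc1c(OC)cc(cc1OC)Oc1c(OC)c(OC)c(OC)cc1Oc1c(OC)cc(cc1OC)OC(=C=O)/C(OC)=C(OC)\C(OC)=C | intermediate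
33 | H–G–F–E–D cyclohexa-2,4-dienone | COc1c(OC)cc(cc1OC)Oc1c(OC)c(OC)c(OC)cc1Oc1c(OC)cc(cc1OC)Oc1c(OC)c(OC)c(OC)cc1Oc1c(OC)cc(cc1OC)OC1=C(OC)C(OC)=C(OC)CC1=O | intermediate
34 | H–G–F–E–D–C phenol (free OH at C1 of ring C) | COc1c(OC)cc(cc1OC)Oc1c(OC)c(OC)c(OC)cc1Oc1c(OC)cc(cc1OC)Oc1c(OC)c(OC)c(OC)cc1Oc1c(OC)cc(cc1OC)Oc1c(OC)c(OC)c(OC)cc1O | intermediate
35 | H–G–F–E–D–C–B benzyl ether | COc1c(OC)cc(cc1OC)Oc1c(OC)c(OC)c(OC)cc1Oc1c(OC)cc(cc1OC)Oc1c(OC)c(OC)c(OC)cc1Oc1c(OC)cc(cc1OC)Oc1c(OC)c(OC)c(OC)cc1Oc1c(OC)cc(cc1OC)OCc1ccccc1 | intermediate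
36 | H–G–F–E–D–C–B phenol (free OH at C1 of ring B) | COc1c(OC)cc(cc1OC)Oc1c(OC)c(OC)c(OC)cc1Oc1c(OC)cc(cc1OC)Oc1c(OC)c(OC)c(OC)cc1Oc1c(OC)cc(cc1OC)Oc1c(OC)c(OC)c(OC)cc1Oc1c(OC)cc(cc1OC)O | intermediate
37 | 2-iodo-1,3,5-trimethoxybenzene | COc1cc(OC)c(I)c(OC)c1 | starting material
38 | henicosamethyl ether of the target | COc1c(OC)cc(cc1OC)Oc1c(OC)c(OC)c(OC)cc1Oc1c(OC)cc(cc1OC)Oc1c(OC)c(OC)c(OC)cc1Oc1c(OC)cc(cc1OC)Oc1c(OC)c(OC)c(OC)cc1Oc1c(OC)cc(cc1OC)Oc1c(OC)cc(OC)cc1OC | intermediate
39 | CNP0206369.0 | Oc1cc(O)c(Oc2cc(O)c(Oc3cc(O)c(O)c(O)c3Oc3cc(O)c(Oc4cc(O)c(O)c(O)c4Oc4cc(O)c(Oc5cc(O)c(O)c(O)c5Oc5cc(O)c(O)c(O)c5)c(O)c4)c(O)c3)c(O)c2)c(O)c1 | target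

**Step count**

Total steps: 23. Longest linear sequence: 19 steps (steps 1–3, 5, 6 and 10–23, from squaric acid). The vinyllithium reagent 7 is made in a one-step side branch (step 4) and the ring F/D/B unit 18 in a three-step side branch (steps 7–9).

**Steps most likely to fail**

1. Step 5 (the same risk recurs in steps 13 and 18). What may go wrong: the vinyllithium attacks the carbonyl next to the aryloxy carbon, or adds in conjugate fashion with expulsion of aryloxide, in competition with the wanted 1,2-addition. The cyclobutenone would then be regioisomerically impure and would expand to an isomeric phenol. Fallback, setting out from 2 and 4 and returning at 9: squaryl dichloride 2 would be esterified with two equivalents of 4 (iPr2NEt, CH2Cl2, −78 to 0 °C) to the symmetrical 3,4-bis(3,4,5-trimethoxyphenoxy)cyclobut-3-ene-1,2-dione F1, whose two carbonyls are equivalent, so the addition has no regiochemical choice. Addition of 7 from step 4 and trapping with MeOTf would pass through lithium alkoxide F2 to 4-methoxy-4-(1-methoxyvinyl)-2,3-bis(3,4,5-trimethoxyphenoxy)cyclobut-2-en-1-one F3. Vinylogous transesterification (MeOH, catalytic K2CO3, THF, 0 °C) should then exchange only the aryloxy group on C3, the β-carbon of the enone, for methoxy by addition–elimination. This gives 9 and returns one equivalent of 4; the C2 aryloxy group is not at an electrophilic position and stays.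

2. Step 10 (the same risk recurs in steps 15, 20 and 22). What may go wrong: oxidative addition of copper into the electron-rich, doubly ortho-substituted iodide is slow, so reductive deiodination and oxidative decay of the electron-rich phenoxide outpace ether formation. Fallback, setting out from 12 and returning at 20: 12 would be coupled with commercial 4-bromo-3,5-dimethoxybenzaldehyde (CuI, picolinic acid, K3PO4, DMSO, 90 °C), whose para formyl group activates the halide toward substitution. This should give 3,5-dimethoxy-4-[3,4,5-trimethoxy-2-(3,4,5-trimethoxyphenoxy)phenoxy]benzaldehyde F4. Baeyer–Villiger oxidation (mCPBA, NaHCO3, CH2Cl2, 0 °C), in which the electron-rich aryl group migrates, would give the aryl formate 3,5-dimethoxy-4-[3,4,5-trimethoxy-2-(3,4,5-trimethoxyphenoxy)phenoxy]phenyl formate F5. Methanolysis (MeOH, catalytic K2CO3, rt) would then give phenol 20, so the benzyl ether 19 and its hydrogenolysis are bypassed.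

3. Step 23. What may go wrong: ether cleavage is incomplete across twenty-one sites, and the free polyphenol is lost by air oxidation and irreversible adsorption during isolation. Fallback, setting out from 38 and returning at 39: after exhaustive BBr3 cleavage and methanol quench the crude polyphenol would not be purified but peracetylated (Ac2O, pyridine, DMAP, rt) to the henicosaacetate of the target F6. This is a stable, non-polar compound that can be purified on silica and checked for complete deprotection. Acid-catalysed methanolysis under argon (HCl in degassed MeOH, rt) followed by evaporation would then release 39 without chromatography of the free phenol.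

**Further compounds**

F1 | step 5 | 3,4-bis(3,4,5-trimethoxyphenoxy)cyclobut-3-ene-1,2-dione | COc1c(OC)cc(cc1OC)OC1=C(Oc2cc(OC)c(OC)c(OC)c2)C(=O)C1=O
F2 | step 5 | lithium alkoxide of F3 (racemic, not isolated) | COc1c(OC)cc(cc1OC)OC1=C(Oc2cc(OC)c(OC)c(OC)c2)C([O-])(C(OC)=C)C1=O.[Li+]
F3 | step 5 | 4-methoxy-4-(1-methoxyvinyl)-2,3-bis(3,4,5-trimethoxyphenoxy)cyclobut-2-en-1-one (racemic) | COc1c(OC)cc(cc1OC)OC1=C(Oc2cc(OC)c(OC)c(OC)c2)C(OC)(C(OC)=C)C1=O
F4 | step 10 | 3,5-dimethoxy-4-[3,4,5-trimethoxy-2-(3,4,5-trimethoxyphenoxy)phenoxy]benzaldehyde | COc1c(OC)cc(cc1OC)Oc1c(OC)c(OC)c(OC)cc1Oc1c(OC)cc(C=O)cc1OC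
F5 | step 10 | 3,5-dimethoxy-4-[3,4,5-trimethoxy-2-(3,4,5-trimethoxyphenoxy)phenoxy]phenyl formate | COc1c(OC)cc(cc1OC)Oc1c(OC)c(OC)c(OC)cc1Oc1c(OC)cc(cc1OC)OC=O
F6 | step 23 | henicosaacetate of the target | CC(=O)Oc1c(OC(C)=O)cc(cc1OC(C)=O)Oc1c(OC(C)=O)c(OC(C)=O)c(OC(C)=O)cc1Oc1c(OC(C)=O)cc(cc1OC(C)=O)Oc1c(OC(C)=O)c(OC(C)=O)c(OC(C)=O)cc1Oc1c(OC(C)=O)cc(cc1OC(C)=O)Oc1c(OC(C)=O)c(OC(C)=O)c(OC(C)=O)cc1Oc1c(OC(C)=O)cc(cc1OC(C)=O)Oc1c(OC(C)=O)cc(OC(C)=O)cc1OC(C)=O
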